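The readings stem from a simulated flask for an exercise, noise included.

The pitfall in your quick number is the ratio. The epsilon flask has 2.00 times as much partner as starting material, just as the theta run has, so you copied theta's 80.6% at 60 h. But epsilon is charged at a third of theta's concentrations, and that is what the copy passes over.

| flask | starting material | partner | time |
|---|---|---|---|
| theta | 0.600 M | 1.20 M |  |
| zeta | 0.600 M | 2.40 M |  |
| eta | 0.900 M | 1.20 M |  |
| epsilon | 0.200 M | 0.400 M | 60 h |

| run | time / h | [target] / M |
|---|---|---|
| theta run | 7.5 | 0.2542 |
| theta run | 15 | 0.3607 |
| theta run | 22 | 0.4037 |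
| theta run | 30 | 0.4435 |
| theta run | 38 | 0.4588 |
| theta run | 45 | 0.4683 |
| theta run | 52 | 0.4740 |
| theta run | 60 | 0.4835 |
| zeta run | 7.5 | 0.4103 |
| zeta run | 15 | 0.5018 |
| zeta run | 22 | 0.5368 |
| zeta run | 30 | 0.5541 |
| zeta run | 38 | 0.5592 |
| zeta run | 45 | 0.5642 |
| zeta run | 52 | 0.5622 |
| zeta run | 60 | 0.5639 |
| eta run | 7.5 | 0.3707 |
| eta run | 15 | 0.5096 |
| eta run | 22 | 0.5734 |
| eta run | 30 | 0.6126 |
| eta run | 38 | 0.6386 |
| eta run | 45 | 0.6513 |
| eta run | 52 | 0.6630 |
| eta run | 60 | 0.6704 |

(scatter of a reading: 0.002 M)

- apparent order in [starting material] of the starting rate, round the charge of the theta run (the rate where two percent of its starting material have turned into target) (one fixed amount of target, the same in the runs compared)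
- apparent order in [partner] of the starting rate, round the charge of the theta run (the rate where two percent of its starting material have turned into target)
- target in the epsilon run at 60 h, as a share of the starting material charged

- Overall: starting material + partner -> target.
- Constant volume, constant temperature.
- "The second partner" is partner.
- An order is taken over about fifteen percent of the charge, up and down.

Here is how we reckon instead. Theta's last reading stands at 1.87 M⁻¹ on the pairing clock, the logarithm of the fraction of partner left over the fraction of starting material left, divided by the partner's excess at the start; this is the integrated second-order law. At 7.5 h the theta, zeta and eta runs read 0.522 M⁻¹, 0.536 M⁻¹ and 0.538 M⁻¹, so across these charges we put both orders at first order. Later the clock slows: from 7.5 h to 60 h time grows 8.00 times and theta's clock 3.58 times. At the end eta reads 1.83 M⁻¹, near theta, while zeta reads 1.41 M⁻¹. We therefore carry theta's reading to epsilon, whose excess is a third of theta's. That gives 47.6% of the starting material, the limiting reagent, which is less than your copy.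

The forecast gives orders 1.03 and 1 and 47%, slightly under ours, and reads that “the early rate is close to first order in each reactant”.

The epsilon flask gave 50.9% at 60 h, with orders 1.0 and 1.0, and the forecast held within its margins.

    starting material + partner → target + by-product (0.07992 M⁻¹ h⁻¹)
    partner → lost reagent (0.01912 h⁻¹)
    starting material → decomposed substrate (0.009216 h⁻¹)

Over those hours in the epsilon flask, pairing ran beside the partner's loss to lost reagent, with a half-life of 36.3 h, and the starting material's decay to decomposed substrate, with a half-life of 75.2 h, and the pairing clock came to 2.09 M⁻¹, higher than theta's 1.87 M⁻¹. Early in the eta run, target came to a quarter of the starting material charged by 3.52 h, where the clock reads 0.267 M⁻¹, and the theta run, at that share by 3.38 h, reads 0.257 M⁻¹.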